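C5, C6, C7 and C8 of ring A of target 16 (4',7-dihydroxy-3,5,6,8-tetramethoxyflavone, achiral) are four adjacent carbons that each carry oxygen, which is the pattern of a squaric ester. The fusion bond C4a=C8a is also the enol-ether C=C of the 4-pyranone ring C, and together these two features are the retron of a cyclobutenone ring expansion.
Cuts, in order: O-benzyl at C7 and C4' and O-methyl at C5 and C8; C5–C4a (ring A back to a 4-hydroxy-4-pyranonylcyclobutenone); the C7 O-benzyl back to O-methyl; C8–C8a (pyranonyl anion plus dimethyl squarate); then O1–C8a, C2–C3 and C4–C4a of ring C.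
Forward: ring B is bought, ring C is built in steps 1 and 2, the four-membered ring is attached in step 3, ring A closes in step 5, and methylation and hydrogenolysis finish the route.
Symmetric dimethyl squarate is coupled so that no regioisomer can form. The future C7 oxygen is differentiated afterwards (step 4), because only that methoxyl is a vinylogous ester.
Stereochemistry: the target has none; the one carbinol stereocentre of 10 and 11 is racemic and disappears when ring A becomes aromatic.

Key step: step 5

Assumption: 10, 11 and 13 are racemates (one enantiomer of 10 and 11 is drawn), which is harmless because their stereocentres are lost in step 5.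

Step 1
Reactants: 1 2-methoxy-N-methoxy-N-methylacetamide; 2 ethynylmagnesium bromide
Product: 4 (E)-4-(dimethylamino)-1-methoxybut-3-en-2-one, via 1-methoxybut-3-yn-2-one 3 (not isolated)
Conditions: HC≡CMgBr (0.5 M, THF), 0 °C; cold 1 M HCl, Et2O extraction; Me2NH (2 M in THF), 0 °C
Reagents that add atoms: dimethylamine, CNC
Why: The Weinreb ketone synthesis stops at the ynone because the magnesium chelate lasts until the acidic quench, which also keeps the released N,O-dimethylhydroxylamine protonated, and the terminal ynone then takes up dimethylamine by aza-Michael addition to give the thermodynamically preferred E-enaminone with its amino carbon at the future ring position next to oxygen.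

Step 2
Reactants: 4 (E)-4-(dimethylamino)-1-methoxybut-3-en-2-one; 5 4-(benzyloxy)benzoyl chloride
Product: 7 2-[4-(benzyloxy)phenyl]-3-methoxy-4H-pyran-4-one, via C-aroylated enaminone 6 (not isolated)
Conditions: LiN(SiMe3)2 (2.2 equiv) added to 4 + 5, THF, −78 °C; then 3 M HCl, THF, rt
Reagents that add atoms: none
Why: C-acylation of an enaminone α'-enolate by an aroyl chloride, then acid-induced addition–elimination of the enol oxygen at the β-amino carbon, is an established 4-pyranone synthesis, with the second equivalent of base covering the greater acidity of diketone 6, and the benzyl ether tolerates both stages.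

Step 3
Reactants: 7 2-[4-(benzyloxy)phenyl]-3-methoxy-4H-pyran-4-one; 8 dimethyl squarate
Product: 10 4-{6-[4-(benzyloxy)phenyl]-5-methoxy-4-oxo-4H-pyran-2-yl}-4-hydroxy-2,3-dimethoxycyclobut-2-en-1-one (racemic), via 6-lithiopyranone 9 (not isolated)
Conditions: 7 added to LiTMP (lithium 2,2,6,6-tetramethylpiperidide, 1.1 equiv), THF, −78 °C; 8, −78 °C; AcOH quench at −78 °C
Reagents that add atoms: none
Why: Deprotonative lithiation with a hindered amide takes the most acidic ring proton, H-6 beside the ring oxygen, as is known for C2–H of chromones and 4-pyridones, and the vinyllithium then adds 1,2 to one of the two equivalent carbonyl groups of symmetric 8 (the standard organolithium–squarate addition), so only one constitutional isomer can form and the new carbinol centre is racemic and of no consequence.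

Step 4
Reactants: 10 4-{6-[4-(benzyloxy)phenyl]-5-methoxy-4-oxo-4H-pyran-2-yl}-4-hydroxy-2,3-dimethoxycyclobut-2-en-1-one
Product: 11 3-(benzyloxy)-4-{6-[4-(benzyloxy)phenyl]-5-methoxy-4-oxo-4H-pyran-2-yl}-4-hydroxy-2-methoxycyclobut-2-en-1-one (racemic)
Conditions: BnOH (10 equiv), LiOt-Bu (1.2 equiv), 5 Å molecular sieves, THF, −20 to 0 °C; AcOH quench
Reagents that add atoms: benzyl alcohol, OCc1ccccc1
Why: Proposed new method: in 10 only the C3 methoxyl is a vinylogous ester (β to C1=O) while the C2 methoxyl is a plain enol ether, so benzyloxide should add at C3 and the resulting enolate should expel methoxide from the exocyclic C–O bond that overlaps with it (addition–elimination), with excess benzyl alcohol and methanol-absorbing sieves shifting the equilibrium; the first equivalent of base turns the carbinol into its lithium alkoxide, which disfavours acyl cleavage of C1–C4 because that would place a carbanion next to an oxyanion; the closest known reaction types are the alkoxide-catalysed ester interchange of dialkyl squarates and 3-alkoxyenones and the displacement of the 3-alkoxy group of squarate-derived cyclobutenones by amines; the stereocentre is not touched.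

Step 5
Reactants: 11 3-(benzyloxy)-4-{6-[4-(benzyloxy)phenyl]-5-methoxy-4-oxo-4H-pyran-2-yl}-4-hydroxy-2-methoxycyclobut-2-en-1-one
Product: 14 7-(benzyloxy)-2-[4-(benzyloxy)phenyl]-5,8-dihydroxy-3,6-dimethoxy-4H-chromen-4-one, via (Z)-dienylketene 12 (not isolated), via 4a-H cyclohexadienone 13 (not isolated)
Conditions: degassed toluene (0.01 M), 110 °C, Ar
Reagents that add atoms: none
Why: Heat breaks the C1–C4 bond of the cyclobutenone in a conrotatory 4π electrocyclic opening that gives (Z)-dienylketene 12. The donor hydroxyl on the sp3 carbon prefers to rotate outward, as donors do in cyclobutene openings, so the pyranonyl group swings inward and its C=C lies beside the ketene; this torquoselectivity is the only selectivity required, and the substrate's own OH provides it. A disrotatory 6π electrocyclisation then bonds the electrophilic ketene carbon (future C5) to the pyranone carbon α to the carbonyl (future C4a), which is the nucleophilic β-carbon of the ring enol ether O1–C8a=C4a, and this closes the six-membered carbocycle ring A in 13. Enolisation of the doubly activated C4a–H makes ring A aromatic and the sequence irreversible, leaving hydroxyls at C5 and C8 on either side of the C6 methoxyl and C7 benzyloxy group delivered by the squarate carbons. The closest known reaction is the Moore rearrangement of 4-alkenyl-, 4-aryl- and 4-heteroaryl-4-hydroxycyclobutenones, α-alkoxyvinyl cases included, to hydroquinones. No stereocentre remains in 14, and air is excluded because 14 is an oxidisable hydroquinone.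

Step 6
Reactants: 14 7-(benzyloxy)-2-[4-(benzyloxy)phenyl]-5,8-dihydroxy-3,6-dimethoxy-4H-chromen-4-one
Product: 15 7-(benzyloxy)-2-[4-(benzyloxy)phenyl]-3,5,6,8-tetramethoxy-4H-chromen-4-one
Conditions: Me2SO4 (6 equiv), K2CO3 (8 equiv), acetone, reflux, Ar
Reagents that add atoms: dimethyl sulfate, COS(=O)(=O)OC
Why: Williamson-type O-methylation of the two phenoxides, where excess reagent and prolonged reflux are the usual answer to the chelated and slow 5-OH of flavones and the inert atmosphere prevents oxidation of the hydroquinone anion to the 5,8-quinone.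

Step 7
Reactants: 15 7-(benzyloxy)-2-[4-(benzyloxy)phenyl]-3,5,6,8-tetramethoxy-4H-chromen-4-one
Product: 16 7-hydroxy-2-(4-hydroxyphenyl)-3,5,6,8-tetramethoxy-4H-chromen-4-one
Conditions: H2 (1 atm), Pd/C (10 %), EtOAc–MeOH, rt
Reagents that add atoms: none
Why: Catalytic hydrogenolysis cleaves both benzylic C–O bonds under ambient pressure while the aryl methyl ethers and the tetrasubstituted C2=C3 bond of the chromone stay intact, which frees exactly the C7 and C4' hydroxyls.

Compound list
1 | 2-methoxy-N-methoxy-N-methylacetamide | COCC(=O)N(C)OC | starting material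
2 | ethynylmagnesium bromide | C#C[Mg]Br | starting material
3 | 1-methoxybut-3-yn-2-one | COCC(=O)C#C | intermediate
4 | (E)-4-(dimethylamino)-1-methoxybut-3-en-2-one | COCC(=O)/C=C/N(C)C | intermediate
5 | 4-(benzyloxy)benzoyl chloride | O=C(Cl)c1ccc(OCc2ccccc2)cc1 | starting material
6 | (E)-1-[4-(benzyloxy)phenyl]-5-(dimethylamino)-2-methoxypent-4-ene-1,3-dione (C2 enolisable, unassigned) | CN(C)/C=C/C(=O)C(OC)C(=O)c1ccc(OCc2ccccc2)cc1 | intermediate
7 | 2-[4-(benzyloxy)phenyl]-3-methoxy-4H-pyran-4-one | O=c1ccoc(-c2ccc(OCc3ccccc3)cc2)c1OC | intermediate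
8 | dimethyl squarate (3,4-dimethoxycyclobut-3-ene-1,2-dione) | COC1=C(OC)C(=O)C1=O | starting material
9 | {6-[4-(benzyloxy)phenyl]-5-methoxy-4-oxo-4H-pyran-2-yl}lithium | [Li]c1cc(=O)c(OC)c(-c2ccc(OCc3ccccc3)cc2)o1 | intermediate
10 | 4-{6-[4-(benzyloxy)phenyl]-5-methoxy-4-oxo-4H-pyran-2-yl}-4-hydroxy-2,3-dimethoxycyclobut-2-en-1-one (racemic, one enantiomer drawn) | O=C1C(OC)=C(OC)[C@]1(O)c1cc(=O)c(OC)c(-c2ccc(OCc3ccccc3)cc2)o1 | intermediate
11 | 3-(benzyloxy)-4-{6-[4-(benzyloxy)phenyl]-5-methoxy-4-oxo-4H-pyran-2-yl}-4-hydroxy-2-methoxycyclobut-2-en-1-one (racemic, one enantiomer drawn) | O=C1C(OC)=C(OCc2ccccc2)[C@]1(O)c1cc(=O)c(OC)c(-c2ccc(OCc3ccccc3)cc2)o1 | intermediate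
12 | (3Z)-3-(benzyloxy)-4-{6-[4-(benzyloxy)phenyl]-5-methoxy-4-oxo-4H-pyran-2-yl}-4-hydroxy-2-methoxybuta-1,3-dien-1-one | O=C=C(OC)/C(OCc1ccccc1)=C(/O)c1cc(=O)c(OC)c(-c2ccc(OCc3ccccc3)cc2)o1 | intermediate
13 | 7-(benzyloxy)-2-[4-(benzyloxy)phenyl]-8-hydroxy-3,6-dimethoxy-4aH-chromene-4,5-dione (racemic) | O=C1C(OC)=C(OCc2ccccc2)C(O)=C3OC(c4ccc(OCc5ccccc5)cc4)=C(OC)C(=O)C13 | intermediate
14 | 7-(benzyloxy)-2-[4-(benzyloxy)phenyl]-5,8-dihydroxy-3,6-dimethoxy-4H-chromen-4-one | COc1c(OCc2ccccc2)c(O)c2oc(-c3ccc(OCc4ccccc4)cc3)c(OC)c(=O)c2c1O | intermediate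
15 | 7-(benzyloxy)-2-[4-(benzyloxy)phenyl]-3,5,6,8-tetramethoxy-4H-chromen-4-one | COc1c(OCc2ccccc2)c(OC)c2oc(-c3ccc(OCc4ccccc4)cc3)c(OC)c(=O)c2c1OC | intermediate
16 | 7-hydroxy-2-(4-hydroxyphenyl)-3,5,6,8-tetramethoxy-4H-chromen-4-one (CNP0539397.0) | COc1c(O)c(OC)c2oc(-c3ccc(O)cc3)c(OC)c(=O)c2c1OC | target

Total steps: 7. Longest linear sequence: 7 steps (1 → 4 → 7 → 10 → 11 → 14 → 15 → 16).

Steps most likely to fail

Step 4 (Proposed new method). Benzyloxide may attack the ring carbonyl instead of C3 and cleave the strained ring. The lithium alkoxide may also open prematurely, or the exchange may stall short of completion. The fallback uses known chemistry, sets out from 8 and rejoins at 11. Half-saponification of 8 with one equivalent of aqueous NaOH gives sodium methyl squarate F1. Alkylation with benzyl bromide in DMF gives benzyl methyl squarate F2. Lithiopyranone 9, made as in step 3, is added to F2 at −78 °C. The two carbonyl groups of F2 are electronically alike, so 11 and the 2-benzyloxy-3-methoxy regioisomeric adduct F3 must both be expected and are separated by chromatography. Compound 10 is bypassed.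

Step 3. The base may instead remove H-5 under direction from the carbonyl oxygen, after which β-elimination of the ring oxygen opens the pyranone. Alternatively, 9 may add in conjugate fashion to unmetalated 7. The fallback sets out from 7 and rejoins at 10. Zincation with TMPZnCl·LiCl in THF at 25 °C, which metalates the position next to oxygen in chromones and gives a species that is stable in solution, should furnish the pyranonylzinc chloride F4. Iodolysis with I2 gives the 6-iodopyranone F5. Iodine–magnesium exchange with i-PrMgCl·LiCl at −40 °C gives the pyranonylmagnesium chloride F6, which adds to 8 as Grignard reagents do to squarates.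

Step 5. If the 6π closure onto the pyranone double bond is slow, the reversible ring opening can drain through the minor inward-hydroxyl rotation. In that rotamer the enol OH captures the ketene as a lactone; the ketene may also oligomerise. The fallback sets out from 11 and rejoins at 15. Silylation of the carbinol (Et3SiOTf, 2,6-lutidine, CH2Cl2, −78 to 0 °C) gives the triethylsilyl ether F7. It has no OH to trap the ketene, and its bulkier donor substituent should turn outward even more strongly. Thermolysis then gives the 5-hydroxy-8-(triethylsilyloxy)flavone F8, which is not a free hydroquinone. Treatment with MeI, CsF and K2CO3 in DMF cleaves the silyl ether and methylates both oxygens in one operation.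

Further compounds
F1 | step 4 | sodium 2-methoxy-3,4-dioxocyclobut-1-en-1-olate | [Na+].COC1=C([O-])C(=O)C1=O
F2 | step 4 | 3-(benzyloxy)-4-methoxycyclobut-3-ene-1,2-dione | COC1=C(OCc2ccccc2)C(=O)C1=O
F3 | step 4 | 2-(benzyloxy)-4-{6-[4-(benzyloxy)phenyl]-5-methoxy-4-oxo-4H-pyran-2-yl}-4-hydroxy-3-methoxycyclobut-2-en-1-one (racemic) | O=C1C(OCc2ccccc2)=C(OC)C1(O)c1cc(=O)c(OC)c(-c2ccc(OCc3ccccc3)cc2)o1
F4 | step 3 | {6-[4-(benzyloxy)phenyl]-5-methoxy-4-oxo-4H-pyran-2-yl}zinc chloride | Cl[Zn]c1cc(=O)c(OC)c(-c2ccc(OCc3ccccc3)cc2)o1
F5 | step 3 | 2-[4-(benzyloxy)phenyl]-6-iodo-3-methoxy-4H-pyran-4-one | Ic1cc(=O)c(OC)c(-c2ccc(OCc3ccccc3)cc2)o1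
F6 | step 3 | {6-[4-(benzyloxy)phenyl]-5-methoxy-4-oxo-4H-pyran-2-yl}magnesium chloride | Cl[Mg]c1cc(=O)c(OC)c(-c2ccc(OCc3ccccc3)cc2)o1
F7 | step 5 | 3-(benzyloxy)-4-{6-[4-(benzyloxy)phenyl]-5-methoxy-4-oxo-4H-pyran-2-yl}-2-methoxy-4-[(triethylsilyl)oxy]cyclobut-2-en-1-one (racemic) | O=C1C(OC)=C(OCc2ccccc2)C1(O[Si](CC)(CC)CC)c1cc(=O)c(OC)c(-c2ccc(OCc3ccccc3)cc2)o1
F8 | step 5 | 7-(benzyloxy)-2-[4-(benzyloxy)phenyl]-5-hydroxy-3,6-dimethoxy-8-[(triethylsilyl)oxy]-4H-chromen-4-one | COc1c(OCc2ccccc2)c(O[Si](CC)(CC)CC)c2oc(-c3ccc(OCc4ccccc4)cc3)c(OC)c(=O)c2c1O
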